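**Plan** (ring A: C1′ = biaryl carbon, C2′/C6′ = prenyl, C3′/C4′ = OH; ring B: chromene numbering)
1. Cuts: the biaryl bond C7–C1′ (Suzuki–Miyaura); the C4′–OH bond, carried as a formyl group (Dakin); the prenyl C–C bonds at C2′ and C6′, both delivered from O3′ (ortho-, then para-Claisen); the pyran bonds C4–C4a, O1–C8a and O1–C2 (aryne + 3-methylbut-2-enal).
2. Ring B, forward: the O-heterocycle is first closed on 3-methoxybenzyne as a four-membered oxete (O1–C8a–C4a–C4) and enlarged in the same operation by two atoms (C3, C2) to the 2H-pyran; O-demethylation and C7–H borylation follow.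
3. Ring A, forward: 4-bromo-2-hydroxybenzaldehyde takes up the C2′ prenyl, then the C6′ prenyl; the rings are joined and the formyl group is exchanged for the second catechol OH last.
4. Enabling feature: the pyran ring (O1, C2 with two methyls, C3=C4, C4a, C8a) is the oxa-6π valence isomer of an o-quinone methide, itself the 4π-opened form of a benzoxete bearing a 2-methylprop-1-enyl group on C4; the oxygen on C5, next to C4a, polarises the C4a≡C8a aryne bond and fixes the orientation.
5. Stereochemistry: none to set – no stereocentre, C3=C4 is cis by ring constraint, and the biaryl axis (two ortho H on ring B) is not configurationally stable.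

Key step: step 6

Remark: the target as drawn is achiral (no stereocentre, freely rotating biaryl axis), so no enantiocontrol is required.

**Route**

Step 1
Reactants: 1 4-bromo-2-hydroxybenzaldehyde; 2 3-chloro-3-methylbut-1-yne
Product: 3 4-bromo-2-[(2-methylbut-3-yn-2-yl)oxy]benzaldehyde
Conditions: K2CO3, KI (cat.), CuI (cat.), DMF, 60 °C
Reagents that add atoms: none
Why: Copper-assisted O-alkylation of the phenoxide by the tertiary propargylic chloride is the standard entry to aryl 1,1-dimethylpropargyl ethers, and the aldehyde and aryl bromide are inert to it.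

Step 2
Reactants: 3 4-bromo-2-[(2-methylbut-3-yn-2-yl)oxy]benzaldehyde
Product: 4 4-bromo-2-[(2-methylbut-3-en-2-yl)oxy]benzaldehyde
Conditions: H2 (1 atm), Lindlar catalyst, quinoline, EtOAc, rt
Reagents that add atoms: none
Why: Lindlar semihydrogenation of the terminal alkyne should stop at the alkene, and the poisoned catalyst leaves the C–Br bond and the aldehyde untouched.

Step 3
Reactants: 4 4-bromo-2-[(2-methylbut-3-en-2-yl)oxy]benzaldehyde
Product: 5 4-bromo-2-hydroxy-3-(3-methylbut-2-en-1-yl)benzaldehyde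
Conditions: PhNEt2, 140 °C
Reagents that add atoms: none
Why: Aromatic Claisen rearrangement ([3,3]) of the 1,1-dimethylallyl ether delivers the allyl unit with inversion, i.e. as a linear prenyl group, to the only free ortho carbon (between OH and C–Br), and enolisation restores the phenol.

Step 4
Reactants: 5 4-bromo-2-hydroxy-3-(3-methylbut-2-en-1-yl)benzaldehyde; 6 1-bromo-3-methylbut-2-ene (prenyl bromide)
Product: 7 4-bromo-3-(3-methylbut-2-en-1-yl)-2-[(3-methylbut-2-en-1-yl)oxy]benzaldehyde
Conditions: K2CO3, DMF, rt → 40 °C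
Reagents that add atoms: none
Why: Williamson O-alkylation (SN2) of the hindered, hydrogen-bonded phenoxide in a dipolar aprotic solvent, where O- rather than C-alkylation is expected.

Step 5
Reactants: 7 4-bromo-3-(3-methylbut-2-en-1-yl)-2-[(3-methylbut-2-en-1-yl)oxy]benzaldehyde
Product: 9 4-bromo-2-hydroxy-3,5-bis(3-methylbut-2-en-1-yl)benzaldehyde, via 4-bromo-1-(2-methylbut-3-en-2-yl)-5-(3-methylbut-2-en-1-yl)-6-oxocyclohexa-2,4-diene-1-carbaldehyde 8 (not isolated)
Conditions: PhNEt2, 190 °C, sealed tube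
Reagents that add atoms: none
Why: para-Claisen rearrangement: with both ortho carbons substituted, the first [3,3] shift gives the blocked ortho-dienone 8, which cannot enolise and passes the allyl unit on by a Cope [3,3] shift to the free para carbon, the two inversions returning a linear prenyl group before enolisation to the phenol.

Step 6
Reactants: 10 3-methoxy-2-(trimethylsilyl)phenyl trifluoromethanesulfonate; 11 3-methylbut-2-enal
Product: 15 5-methoxy-2,2-dimethyl-2H-chromene, via 3-methoxybenzyne 12 (not isolated), via 3-methoxy-2-(2-methylprop-1-en-1-yl)-2H-benzo[b]oxete 13 (not isolated), via (6Z)-5-methoxy-6-(3-methylbut-2-en-1-ylidene)cyclohexa-2,4-dien-1-one 14 (not isolated)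
Conditions: CsF (3 equiv), 11 (5 equiv), MeCN, rt → 50 °C
Reagents that add atoms: none
Why: Fluoride-induced 1,2-elimination of Me3SiF and triflate from 10 gives 3-methoxybenzyne 12; the carbonyl oxygen of 11 adds to its C8a terminus and the resulting C4a aryl anion collapses onto the carbonyl carbon, a stepwise formal [2+2] that closes the four-membered oxete ring O1–C8a–C4a–C4 of 13 (4-exo collapse of the zwitterion). The strain of 13 then drives a two-atom ring expansion: thermally allowed 4π-electrocyclic opening of the O1–C4 bond gives the Z o-quinone methide 14, whose O=C8a–C4a=C4–C3=C2 array closes by oxa-6π electrocyclisation (disrotatory, O1–C2 bond, rearomatising ring B) to the 2H-pyran, so that C3 and C2 end up inserted between C4 and O1. The closest known reaction type is the conversion of arynes with α,β-unsaturated aldehydes into 2H-chromenes. No stereocentre is formed, since C2 carries two methyl groups and C3=C4 is cis by ring constraint. The step needs regioselectivity (O to C8a, C to C4a), secured by the OMe group next to C4a, which distorts the aryne so that nucleophiles add at the remote carbon, and chemoselectivity for carbonyl [2+2] over hetero-[4+2] or ene reaction, favoured by the β,β-dimethyl terminus and the excess of 11.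

Step 7
Reactants: 15 5-methoxy-2,2-dimethyl-2H-chromene
Product: 16 2,2-dimethyl-2H-chromen-5-ol
Conditions: NaSEt (3 equiv), DMF, 130 °C; then 1 M HCl, 0 °C
Reagents that add atoms: none
Why: SN2 O-demethylation of the aryl methyl ether by thiolate is non-acidic, so the acid-sensitive 2,2-dimethylchromene should survive.

Step 8
Reactants: 16 2,2-dimethyl-2H-chromen-5-ol
Product: 19 2,2-dimethyl-7-(4,4,5,5-tetramethyl-1,3,2-dioxaborolan-2-yl)-2H-chromen-5-ol, via 2-[(2,2-dimethyl-2H-chromen-5-yl)oxy]-4,4,5,5-tetramethyl-1,3,2-dioxaborolane 17 (not isolated), via 2-{[2,2-dimethyl-7-(4,4,5,5-tetramethyl-1,3,2-dioxaborolan-2-yl)-2H-chromen-5-yl]oxy}-4,4,5,5-tetramethyl-1,3,2-dioxaborolane 18 (not isolated)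
Conditions: HBpin (1.1 equiv), THF, rt; then [Ir(OMe)(cod)]2 (1.5 mol %), dtbpy (3 mol %), B2pin2 (1.0 equiv), 80 °C; then MeOH, rt
Reagents that add atoms: bis(pinacolato)diboron, CC1(C)OB(OC1(C)C)B1OC(C)(C)C(C)(C)O1
Why: Sterically controlled Ir-catalysed aromatic C–H borylation (Hartwig–Miyaura) of the in situ O-borylated phenol should occur at C7, the only C–H with no substituted neighbour (C6 and C8 each adjoin an oxygen-bearing carbon, both vinylic C–H adjoin C4a or the quaternary C2), and methanolysis removes the O-boryl group.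

Step 9
Reactants: 19 2,2-dimethyl-7-(4,4,5,5-tetramethyl-1,3,2-dioxaborolan-2-yl)-2H-chromen-5-ol; 9 4-bromo-2-hydroxy-3,5-bis(3-methylbut-2-en-1-yl)benzaldehyde
Product: 20 4-(5-hydroxy-2,2-dimethyl-2H-chromen-7-yl)-2-hydroxy-3,5-bis(3-methylbut-2-en-1-yl)benzaldehyde
Conditions: Pd(OAc)2 (5 mol %), SPhos (10 mol %), K3PO4 (4 equiv), toluene/H2O 10:1, 90 °C
Reagents that add atoms: none
Why: Suzuki–Miyaura coupling in which the SPhos-ligated catalyst handles the di-ortho-substituted aryl bromide (activated by its para formyl group) while the boronate partner has no ortho substituent.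

Step 10
Reactants: 20 4-(5-hydroxy-2,2-dimethyl-2H-chromen-7-yl)-2-hydroxy-3,5-bis(3-methylbut-2-en-1-yl)benzaldehyde
Product: 22 Clusiachromene D, 4-(5-hydroxy-2,2-dimethyl-2H-chromen-7-yl)-3,5-bis(3-methylbut-2-en-1-yl)benzene-1,2-diol, via 4-(5-hydroxy-2,2-dimethyl-2H-chromen-7-yl)-2-hydroxy-3,5-bis(3-methylbut-2-en-1-yl)phenyl formate 21 (not isolated)
Conditions: 30 % H2O2 (1.2 equiv), NaOH (3 equiv), degassed THF/H2O, 0 °C; then aq. Na2S2O4, 1 M HCl to pH 4
Reagents that add atoms: hydrogen peroxide, OO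
Why: Dakin oxidation: hydroperoxide adds to the o-hydroxybenzaldehyde, the electron-rich aryl group migrates to oxygen to give formate 21, which is saponified in situ to the catechol, while nucleophilic HOO− should not epoxidise the unactivated prenyl and chromene alkenes.

**Compound list**
1 | 4-bromo-2-hydroxybenzaldehyde | O=Cc1ccc(Br)cc1O | starting material
2 | 3-chloro-3-methylbut-1-yne | C#CC(C)(C)Cl | starting material
3 | 4-bromo-2-[(2-methylbut-3-yn-2-yl)oxy]benzaldehyde | O=Cc1ccc(Br)cc1OC(C)(C)C#C | intermediate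
4 | 4-bromo-2-[(2-methylbut-3-en-2-yl)oxy]benzaldehyde | O=Cc1ccc(Br)cc1OC(C)(C)C=C | intermediate
5 | 4-bromo-2-hydroxy-3-(3-methylbut-2-en-1-yl)benzaldehyde | O=Cc1ccc(Br)c(CC=C(C)C)c1O | intermediate
6 | 1-bromo-3-methylbut-2-ene | CC(C)=CCBr | starting material
7 | 4-bromo-3-(3-methylbut-2-en-1-yl)-2-[(3-methylbut-2-en-1-yl)oxy]benzaldehyde | O=Cc1ccc(Br)c(CC=C(C)C)c1OCC=C(C)C | intermediate
8 | 4-bromo-1-(2-methylbut-3-en-2-yl)-5-(3-methylbut-2-en-1-yl)-6-oxocyclohexa-2,4-diene-1-carbaldehyde | O=CC1(C(C)(C)C=C)C=CC(Br)=C(CC=C(C)C)C1=O | intermediate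
9 | 4-bromo-2-hydroxy-3,5-bis(3-methylbut-2-en-1-yl)benzaldehyde | O=Cc1cc(CC=C(C)C)c(Br)c(CC=C(C)C)c1O | intermediate
10 | 3-methoxy-2-(trimethylsilyl)phenyl trifluoromethanesulfonate | COc1cccc(OS(=O)(=O)C(F)(F)F)c1[Si](C)(C)C | starting material
11 | 3-methylbut-2-enal | CC(C)=CC=O | starting material
12 | 3-methoxybenzyne | COC1=CC=CC#C1 | intermediate
13 | 3-methoxy-2-(2-methylprop-1-en-1-yl)-2H-benzo[b]oxete | COc1cccc2OC(C=C(C)C)c12 | intermediate
14 | (6Z)-5-methoxy-6-(3-methylbut-2-en-1-ylidene)cyclohexa-2,4-dien-1-one | COC1=CC=CC(=O)/C1=C\C=C(C)C | intermediate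
15 | 5-methoxy-2,2-dimethyl-2H-chromene | COc1cccc2OC(C)(C)C=Cc12 | intermediate
16 | 2,2-dimethyl-2H-chromen-5-ol | Oc1cccc2OC(C)(C)C=Cc12 | intermediate
17 | 2-[(2,2-dimethyl-2H-chromen-5-yl)oxy]-4,4,5,5-tetramethyl-1,3,2-dioxaborolane | CC1(C)OB(Oc2cccc3OC(C)(C)C=Cc23)OC1(C)C | intermediate
18 | 2-{[2,2-dimethyl-7-(4,4,5,5-tetramethyl-1,3,2-dioxaborolan-2-yl)-2H-chromen-5-yl]oxy}-4,4,5,5-tetramethyl-1,3,2-dioxaborolane | CC1(C)OB(Oc2cc(B3OC(C)(C)C(C)(C)O3)cc3OC(C)(C)C=Cc23)OC1(C)C | intermediate
19 | 2,2-dimethyl-7-(4,4,5,5-tetramethyl-1,3,2-dioxaborolan-2-yl)-2H-chromen-5-ol | Oc1cc(B2OC(C)(C)C(C)(C)O2)cc2OC(C)(C)C=Cc12 | intermediate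
20 | 4-(5-hydroxy-2,2-dimethyl-2H-chromen-7-yl)-2-hydroxy-3,5-bis(3-methylbut-2-en-1-yl)benzaldehyde | O=Cc1cc(CC=C(C)C)c(-c2cc(O)c3C=CC(C)(C)Oc3c2)c(CC=C(C)C)c1O | intermediate
21 | 4-(5-hydroxy-2,2-dimethyl-2H-chromen-7-yl)-2-hydroxy-3,5-bis(3-methylbut-2-en-1-yl)phenyl formate | O=COc1cc(CC=C(C)C)c(-c2cc(O)c3C=CC(C)(C)Oc3c2)c(CC=C(C)C)c1O | intermediate
22 | Clusiachromene D | CC(C)=CCc1cc(O)c(O)c(CC=C(C)C)c1-c1cc(O)c2c(c1)OC(C)(C)C=C2 | target

**Step count and risks**
Total steps: 10. Longest linear sequence: 7 (steps 1–5, 9, 10); the ring B branch is steps 6–8.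

Most likely to fail:

- **Step 6.** The aryne may be consumed by pathways other than carbonyl [2+2]: hetero-[4+2] across the O=C–C=C unit, ene reaction with the allylic methyls, or capture of the o-quinone methide by a second aryne. The weakly nucleophilic aldehyde may also trap the aryne too slowly. Fallback, setting out from 11 and returning at 16: 11 would be condensed with commercial cyclohexane-1,3-dione (O=C1CCCC(=O)C1) under ethylenediammonium diacetate catalysis (Knoevenagel condensation, then oxa-6π electrocyclisation) to 2,2-dimethyl-2,6,7,8-tetrahydro-5H-chromen-5-one F1. α-Selenation (LDA, PhSeBr, THF, −78 °C) would give 2,2-dimethyl-6-(phenylselanyl)-2,6,7,8-tetrahydro-5H-chromen-5-one F2. Oxidative syn-elimination (H2O2, 0 °C) and tautomerisation of the resulting dienone would give 16, so that step 7 is not needed. The pyran ring is then built directly in its final size.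

- **Step 5.** The double [3,3] sequence may lose positional fidelity: the two allyl groups can exchange on a common dienone carbon and give reversed prenyl units, and the formyl-bearing dienone can lose its formyl group. Fallback, setting out from 1 and returning at 9: iodination para to the hydroxyl (NIS, cat. TFA, MeCN) would give 4-bromo-2-hydroxy-5-iodobenzaldehyde F3. Chemoselective Stille coupling at the C–I bond with tributyl(3-methylbut-2-en-1-yl)stannane (Pd(PPh3)4, DMF, 70 °C) would give 4-bromo-2-hydroxy-5-(3-methylbut-2-en-1-yl)benzaldehyde F4. O-Alkylation with 2 as in step 1 would give 4-bromo-5-(3-methylbut-2-en-1-yl)-2-[(2-methylbut-3-yn-2-yl)oxy]benzaldehyde F5, and Lindlar semihydrogenation 4-bromo-5-(3-methylbut-2-en-1-yl)-2-[(2-methylbut-3-en-2-yl)oxy]benzaldehyde F6. Ortho-Claisen rearrangement as in step 3, now with only one free position, would give 9 and avoid the para-Claisen altogether.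

- **Step 8.** Regiocontrol may be lost if an O–boryl/ligand interaction steers borylation ortho to oxygen (C6), and the chromene double bond may be hydroborated. Fallback, setting out from 16 and returning at 20: silylation (TIPSCl, imidazole, DMF) would give [(2,2-dimethyl-2H-chromen-5-yl)oxy]tri(propan-2-yl)silane F7, which has a bulky, non-coordinating oxygen substituent and no O–B unit. Ir-catalysed borylation (B2pin2, no HBpin pretreatment) should then follow steric bias only and give {[2,2-dimethyl-7-(4,4,5,5-tetramethyl-1,3,2-dioxaborolan-2-yl)-2H-chromen-5-yl]oxy}tri(propan-2-yl)silane F8. Suzuki coupling with 9 (anhydrous K3PO4, toluene) would give 2-hydroxy-3,5-bis(3-methylbut-2-en-1-yl)-4-{2,2-dimethyl-5-[tri(propan-2-yl)silyloxy]-2H-chromen-7-yl}benzaldehyde F9, and fluoride desilylation (TBAF/AcOH, THF, 0 °C) would give 20.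

**Further compounds**
F1 | step 6 | 2,2-dimethyl-2,6,7,8-tetrahydro-5H-chromen-5-one | O=C1CCCC2=C1C=CC(C)(C)O2
F2 | step 6 | 2,2-dimethyl-6-(phenylselanyl)-2,6,7,8-tetrahydro-5H-chromen-5-one | O=C1C([Se]c2ccccc2)CCC2=C1C=CC(C)(C)O2
F3 | step 5 | 4-bromo-2-hydroxy-5-iodobenzaldehyde | O=Cc1cc(I)c(Br)cc1O
F4 | step 5 | 4-bromo-2-hydroxy-5-(3-methylbut-2-en-1-yl)benzaldehyde | O=Cc1cc(CC=C(C)C)c(Br)cc1O
F5 | step 5 | 4-bromo-5-(3-methylbut-2-en-1-yl)-2-[(2-methylbut-3-yn-2-yl)oxy]benzaldehyde | O=Cc1cc(CC=C(C)C)c(Br)cc1OC(C)(C)C#C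
F6 | step 5 | 4-bromo-5-(3-methylbut-2-en-1-yl)-2-[(2-methylbut-3-en-2-yl)oxy]benzaldehyde | O=Cc1cc(CC=C(C)C)c(Br)cc1OC(C)(C)C=C
F7 | step 8 | [(2,2-dimethyl-2H-chromen-5-yl)oxy]tri(propan-2-yl)silane | CC(C)[Si](Oc1cccc2OC(C)(C)C=Cc12)(C(C)C)C(C)C
F8 | step 8 | {[2,2-dimethyl-7-(4,4,5,5-tetramethyl-1,3,2-dioxaborolan-2-yl)-2H-chromen-5-yl]oxy}tri(propan-2-yl)silane | CC(C)[Si](Oc1cc(B3OC(C)(C)C(C)(C)O3)cc2OC(C)(C)C=Cc12)(C(C)C)C(C)C
F9 | step 8 | 2-hydroxy-3,5-bis(3-methylbut-2-en-1-yl)-4-{2,2-dimethyl-5-[tri(propan-2-yl)silyloxy]-2H-chromen-7-yl}benzaldehyde | O=Cc1cc(CC=C(C)C)c(-c2cc(O[Si](C(C)C)(C(C)C)C(C)C)c3C=CC(C)(C)Oc3c2)c(CC=C(C)C)c1O
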